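## Retrosynthetic overview

1. The C2–aryl bond and the C2 stereocentre are made last, by Rh‑catalysed asymmetric 1,4‑addition of a B‑ring arylzinc (from bromide 13) to transiently silylated 5,7‑dihydroxychromone 5.
2. Chromone 5 comes from resorcinol: C‑acylation, pyranone ring closure, then Ru‑catalysed ketone‑directed C5–H hydroxylation.
3. Bromide 13 comes from 4‑bromophenol: di‑iodination, O‑methylation, mono I/Mg exchange–prenylation, then I‑selective Suzuki coupling with dienylboronate 7.
4. Dienylboronate 7 comes from hydroboration of 2‑methylbut‑1‑en‑3‑yne.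
5. Ring order: both benzene rings are bought; the pyranone ring is the only ring formed (step 2) and becomes the chromanone in step 10.

Assumption: simple atom‑donating reagents (AcOH, DMF‑DMA, I2, MeI, HBpin, HMDS) are treated as reagents and are not numbered.

## Route

**Step 1**
Reactants: 1 resorcinol
Product: 2, 1‑(2,4‑dihydroxyphenyl)ethan‑1‑one
Conditions: AcOH, ZnCl2 (1.2 equiv), 140 °C, 20 min; aq. HCl work‑up
Reagents that add atoms: acetic acid, CC(=O)O
Why: Nencki (Friedel–Crafts) C‑acylation at C4, the position ortho/para to the two OH groups; no stereocentre.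

**Step 2**
Reactants: 2
Product: 3, 7‑hydroxy‑4H‑chromen‑4‑one
Conditions: DMF‑DMA (2.5 equiv), toluene, 95 °C, 3 h; then conc. HCl, CH2Cl2, 40 °C, 2 h
Reagents that add atoms: N,N‑dimethylformamide dimethyl acetal, COC(OC)N(C)C
Why: Enaminone chromone synthesis: condensation at the methyl ketone, then acid‑promoted oxa‑Michael addition and loss of Me2NH closes the pyranone ring.

**Step 3**
Reactants: 3
Product: 4, 5,7‑dihydroxy‑4H‑chromen‑4‑one
Conditions: [RuCl2(p‑cymene)]2 (5 mol%), PhI(OCOCF3)2 (2 equiv), TFA/TFAA 3:1, 80 °C, 6 h; then MeOH/aq. NaHCO3, rt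
Reagents that add atoms: [bis(trifluoroacetoxy)iodo]benzene, O=C(OI(OC(=O)C(F)(F)F)c1ccccc1)C(F)(F)F (supplies the C5 oxygen as a trifluoroacetate, hydrolysed on work‑up)
Why: Ketone‑directed Ru(II) C–H oxygenation via a five‑membered ruthenacycle at the peri C5–H; the 7‑OH is trifluoroacetylated in situ by TFAA, which protects the ring from over‑oxidation, and both esters are cleaved on work‑up.

**Step 4**
Reactants: 4
Product: 5, 5,7‑bis(trimethylsilyloxy)‑4H‑chromen‑4‑one (crude, used directly under Ar)
Conditions: HMDS (4 equiv), TMSCl (5 mol%), MeCN, 80 °C, 2 h; evaporate to dryness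
Reagents that add atoms: hexamethyldisilazane, C[Si](C)(C)N[Si](C)(C)C
Why: Standard phenol per‑silylation (the chelated 5‑OH included); NH3 and excess HMDS are volatile, so an aprotic substrate is obtained without purification.

**Step 5**
Reactants: 6 2‑methylbut‑1‑en‑3‑yne
Product: 7, (E)‑4,4,5,5‑tetramethyl‑2‑(3‑methylbuta‑1,3‑dien‑1‑yl)‑1,3,2‑dioxaborolane
Conditions: HBpin (1.05 equiv), Cp2Zr(H)Cl (5 mol%), Et3N (10 mol%), neat, sealed tube, 40 °C, 16 h
Reagents that add atoms: pinacolborane, CC1(C)OBOC1(C)C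
Why: Zr‑catalysed syn, anti‑Markovnikov hydroboration of the terminal alkyne gives only the E alkenylboronate; the 1,1‑disubstituted alkene is untouched.

**Step 6**
Reactants: 8 4‑bromophenol
Product: 9, 4‑bromo‑2,6‑diiodophenol
Conditions: I2 (2.1 equiv), 30% H2O2 (3 equiv), H2O, 50 °C
Reagents that add atoms: iodine, II
Why: Electrophilic aromatic iodination; with the para position blocked, both ortho positions are iodinated.

**Step 7**
Reactants: 9
Product: 10, 5‑bromo‑1,3‑diiodo‑2‑methoxybenzene
Conditions: MeI (1.5 equiv), K2CO3, DMF, 40 °C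
Reagents that add atoms: iodomethane, CI
Why: Williamson O‑methylation of the acidic dihalophenol.

**Step 8**
Reactants: 10; 11 1‑bromo‑3‑methylbut‑2‑ene (prenyl bromide)
Product: 12, 5‑bromo‑1‑iodo‑2‑methoxy‑3‑(3‑methylbut‑2‑en‑1‑yl)benzene
Conditions: i‑PrMgCl·LiCl (1.05 equiv), THF, −40 °C, 30 min; CuI (10 mol%), 11 (1.3 equiv), −40 → 0 °C
Reagents that add atoms: none (11 is a reactant)
Why: Turbo‑Grignard I/Mg exchange occurs once, at an iodide ortho to OMe and faster than at Br, and the resulting arylmagnesium resists a second exchange, which desymmetrises the two iodides; Cu‑catalysed allylic substitution at the unhindered α‑carbon of prenyl bromide gives the linear prenyl arene.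

**Step 9**
Reactants: 12; 7
Product: 13, 5‑bromo‑2‑methoxy‑1‑(3‑methylbut‑2‑en‑1‑yl)‑3‑[(1E)‑3‑methylbuta‑1,3‑dien‑1‑yl]benzene
Conditions: Pd(PPh3)4 (4 mol%), K3PO4 (3 equiv), THF/H2O 5:1, 45 °C, trace BHT
Reagents that add atoms: none
Why: Suzuki–Miyaura coupling; oxidative addition at C–I is far faster than at C–Br at 45 °C with PPh3, and alkenyl transfer is stereoretentive, so the E diene is installed and the bromide is kept.

**Step 10**
Reactants: 13; 5
Product: 14, (2S)‑5,7‑dihydroxy‑2‑{4‑methoxy‑3‑(3‑methylbut‑2‑en‑1‑yl)‑5‑[(1E)‑3‑methylbuta‑1,3‑dien‑1‑yl]phenyl}‑2,3‑dihydro‑4H‑chromen‑4‑one (target)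
Conditions: 13 (1.3 equiv), n‑BuLi (1.0 equiv per 13), THF, −78 °C, 10 min; ZnCl2 (1.4 equiv), −78 → 0 °C; cannulate into 5 (1.0 equiv), [RhCl((S)‑binap)]2 (3 mol% Rh), TMSCl (1.5 equiv), THF, 20 °C, 6 h; then AcOH/KF, MeOH–H2O, 0 °C → rt, 30 min
Reagents that add atoms: none retained (TMSCl, C[Si](C)(C)Cl, silylates the enolate transiently; all silyl groups are removed in the work‑up)
Why: Proposed new method: Rh(I)/(S)‑BINAP‑catalysed asymmetric 1,4‑arylation of a transiently per‑O‑silylated polyhydroxychromone with an arylzinc chloride and TMSCl, with the silyl groups acting as traceless protection. ArZnCl transmetalates to Rh–Cl; the chromone C2=C3 inserts enantioselectively into the aryl–Rh bond, on the same enone face that gives (S)‑3‑arylcyclohexanones with (S)‑BINAP and hence 2S here (to be confirmed by chiral HPLC/CD against a racemate made with rac‑BINAP). TMSCl then silylates the Rh oxa‑π‑allyl to a 4‑silyloxy‑2H‑chromene, regenerating Rh–Cl; this blocks β‑aryloxide elimination (ring opening, racemisation) and the aprotic medium keeps the ArO–TMS groups intact. ArZnCl and aryl–Rh do not add to the unactivated diene or prenyl group at 20 °C, and the buffered fluoride work‑up frees the ketone and both phenols without acid or base that would harm the diene or C2. Closest known reaction type: Hayashi–Miyaura‑type Rh/bisphosphine asymmetric 1,4‑addition, in its arylzinc/TMSCl variant on N‑acyl‑4‑quinolones and 2,3‑dihydro‑4‑pyridones, and arylboronic acid additions to O‑protected chromones.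

## Compound list

1 | resorcinol | Oc1cccc(O)c1 | starting material
2 | 1‑(2,4‑dihydroxyphenyl)ethan‑1‑one | CC(=O)c1ccc(O)cc1O | intermediate
3 | 7‑hydroxy‑4H‑chromen‑4‑one | O=c1ccoc2cc(O)ccc12 | intermediate
4 | 5,7‑dihydroxy‑4H‑chromen‑4‑one | O=c1ccoc2cc(O)cc(O)c12 | intermediate
5 | 5,7‑bis(trimethylsilyloxy)‑4H‑chromen‑4‑one | O=c1ccoc2cc(O[Si](C)(C)C)cc(O[Si](C)(C)C)c12 | intermediate
6 | 2‑methylbut‑1‑en‑3‑yne | C=C(C)C#C | starting material
7 | (E)‑4,4,5,5‑tetramethyl‑2‑(3‑methylbuta‑1,3‑dien‑1‑yl)‑1,3,2‑dioxaborolane | C=C(C)/C=C/B1OC(C)(C)C(C)(C)O1 | intermediate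
8 | 4‑bromophenol | Oc1ccc(Br)cc1 | starting material
9 | 4‑bromo‑2,6‑diiodophenol | Oc1c(I)cc(Br)cc1I | intermediate
10 | 5‑bromo‑1,3‑diiodo‑2‑methoxybenzene | COc1c(I)cc(Br)cc1I | intermediate
11 | 1‑bromo‑3‑methylbut‑2‑ene (prenyl bromide) | CC(C)=CCBr | starting material
12 | 5‑bromo‑1‑iodo‑2‑methoxy‑3‑(3‑methylbut‑2‑en‑1‑yl)benzene | COc1c(I)cc(Br)cc1CC=C(C)C | intermediate
13 | 5‑bromo‑2‑methoxy‑1‑(3‑methylbut‑2‑en‑1‑yl)‑3‑[(1E)‑3‑methylbuta‑1,3‑dien‑1‑yl]benzene | C=C(C)/C=C/c1cc(Br)cc(CC=C(C)C)c1OC | intermediate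
14 | (2S)‑5,7‑dihydroxy‑2‑{4‑methoxy‑3‑(3‑methylbut‑2‑en‑1‑yl)‑5‑[(1E)‑3‑methylbuta‑1,3‑dien‑1‑yl]phenyl}‑2,3‑dihydro‑4H‑chromen‑4‑one | C=C(C)/C=C/c1cc([C@@H]2CC(=O)c3c(O)cc(O)cc3O2)cc(CC=C(C)C)c1OC | target

## Summary

Total step count: 10.
Longest linear sequence: 5 (steps 1–4 and 10, or steps 6–10).

Steps most likely to fail, with fallbacks:

1. **Step 10 (proposed new method).** Risks are low reactivity of the electron‑rich silylated chromone, interference by the diene, and loss of the TMS groups. Fallback, known chemistry: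
   - Protect 4 as the isolated 5,7‑bis(TIPS) ether (TIPSOTf, 2,6‑lutidine).
   - Convert the B‑ring bromide to the arylboronic acid (n‑BuLi; B(Oi‑Pr)3; H3O+). If the free diene is the problem, carry it masked as the tertiary allylic alcohol from Heck coupling of 12 with 2‑methylbut‑3‑en‑2‑ol.
   - Run the established aqueous Rh(I)/chiral diene (or Pd(II)/PyOX) arylboronic acid 1,4‑addition to the O‑protected chromone.
   - Finish with Burgess dehydration (if masked) and TBAF/AcOH desilylation.

2. **Step 3 (Ru C5–H hydroxylation on the free 7‑hydroxychromone).** Fallback: install the third oxygen before the heterocycle is built. Resorcinol → 1,3‑dimethoxybenzene → Ir‑catalysed meta C–H borylation/oxidation to 3,5‑dimethoxyphenol → Ac2O/BF3 ortho‑acylation → DMF‑DMA/HCl chromone closure → BBr3 demethylation to 4.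

3. **Step 9 (I‑selective Suzuki coupling with the polymerisation‑prone dienylboronate).** Fallback: I‑selective Heck coupling of 12 with 2‑methylbut‑3‑en‑2‑ol (Pd(OAc)2, Et3N) to the E tertiary allylic alcohol, then dehydration (MsCl/Et3N or Burgess reagent) to 13.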